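**Retrosynthetic overview**

1. The target comes from hydrolysis of a 7,8-O-isopropylidene ketal and α-methylenation of the lactone; the C9 isobutyrate is installed early and is the only C9 protecting group.
2. The ten-membered carbocycle (third ring, formed last) comes from ring-closing metathesis at C1=C10 of a diene that already carries the spiro dioxolane/γ-lactone core.
3. The γ-lactone (second ring) comes from 1,2-reduction of a C6 dienone and closure of the C6 alkoxide onto a tert-butyl ester.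
4. The key C6–C7 bond comes from a visible-light nickel/iridium decarboxylative acylation of a tertiary dioxolane carboxylic acid with (2E)-3-methylhepta-2,6-dienoyl chloride; the planar C7 radical is acylated anti to the C8 side chain.
5. The acid comes from dimethyl 2,3-O-isopropylidene-L-tartrate (dioxolane = first ring, C8 bought; C7–C11 by enolate alkylation, C9 by chelate-controlled ketone reduction); the acyl chloride comes from hex-1-en-5-yne.

Assumption: C1–C15 are the germacrane positions of the target (lactone O on C6, OH on C7 and C8, ester on C9); reagents without a number are purchased.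

**Step 1**
Reactants: 1 dimethyl (4R,5R)-2,2-dimethyl-1,3-dioxolane-4,5-dicarboxylate
Product: 3 dimethyl (4R,5R)-4-(2-tert-butoxy-2-oxoethyl)-2,2-dimethyl-1,3-dioxolane-4,5-dicarboxylate, via lithium ester enolate 2 (not isolated)
Conditions: LiN(i-Pr)2, THF/DMPU, −78 °C, 15 min; BrCH2CO2t-Bu, −78 → −50 °C
Reagents that add atoms: tert-butyl bromoacetate, CC(C)(C)OC(=O)CBr
Why: C-alkylation of the tartrate acetonide ester enolate (the substrate is C2-symmetric, so either ester gives the same enolate) with a reactive α-halo ester outruns β-elimination at −78 °C; the electrophile is expected to enter cis to the neighbouring ester (retention, 4R), but this C7 configuration is reset in step 8, and C8 (ring C5) is untouched.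

**Step 2**
Reactants: 3 dimethyl (4R,5R)-4-(2-tert-butoxy-2-oxoethyl)-2,2-dimethyl-1,3-dioxolane-4,5-dicarboxylate
Product: 5 methyl (4R,5R)-4-(2-tert-butoxy-2-oxoethyl)-2,2-dimethyl-5-(2-methylprop-2-enoyl)-1,3-dioxolane-4-carboxylate, via Weinreb amide 4 (not isolated)
Conditions: MeNH(OMe)·HCl, i-PrMgCl, THF, −20 °C; then CH2=C(Me)MgBr, −20 → 0 °C; aq. NH4Cl
Reagents that add atoms: isopropenylmagnesium bromide, CC(=C)[Mg]Br
Why: One-pot Weinreb ketone synthesis; the magnesium amide attacks only the ester on the CH carbon (the ester on the quaternary carbon and the tert-butyl ester are too hindered), and the chelated tetrahedral adduct stops at the ketone and shields the α-stereocentre from enolisation.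

**Step 3**
Reactants: 5 methyl (4R,5R)-4-(2-tert-butoxy-2-oxoethyl)-2,2-dimethyl-5-(2-methylprop-2-enoyl)-1,3-dioxolane-4-carboxylate
Product: 6 methyl (4R,5S)-4-(2-tert-butoxy-2-oxoethyl)-5-[(1S)-1-hydroxy-2-methylprop-2-en-1-yl]-2,2-dimethyl-1,3-dioxolane-4-carboxylate
Conditions: Zn(BH4)2, Et2O, −30 °C
Reagents that add atoms: none
Why: Chelation-controlled (Cram chelate) 1,2-reduction; zinc bridges the ketone and ring oxygen O8, hydride enters from the H8 face and gives the 8,9-anti alcohol (9S); esters and the enone C=C are not reduced.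

**Step 4**
Reactants: 6 methyl (4R,5S)-4-(2-tert-butoxy-2-oxoethyl)-5-[(1S)-1-hydroxy-2-methylprop-2-en-1-yl]-2,2-dimethyl-1,3-dioxolane-4-carboxylate
Product: 7 methyl (4R,5S)-4-(2-tert-butoxy-2-oxoethyl)-2,2-dimethyl-5-[(1S)-2-methyl-1-(2-methylpropanoyloxy)prop-2-en-1-yl]-1,3-dioxolane-4-carboxylate
Conditions: (i-PrCO)2O, Et3N, DMAP (cat.), CH2Cl2, 0 → 25 °C
Reagents that add atoms: isobutyric anhydride, CC(C)C(=O)OC(=O)C(C)C
Why: DMAP-catalysed (Steglich-type) acylation of the only free hydroxyl installs the target's isobutyrate, which also protects C9–OH; no stereocentre is touched.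

**Step 5**
Reactants: 7 methyl (4R,5S)-4-(2-tert-butoxy-2-oxoethyl)-2,2-dimethyl-5-[(1S)-2-methyl-1-(2-methylpropanoyloxy)prop-2-en-1-yl]-1,3-dioxolane-4-carboxylate
Product: 8 (4R,5S)-4-(2-tert-butoxy-2-oxoethyl)-2,2-dimethyl-5-[(1S)-2-methyl-1-(2-methylpropanoyloxy)prop-2-en-1-yl]-1,3-dioxolane-4-carboxylic acid
Conditions: LiI, EtOAc, reflux; then aq. HCl (pH 3), 0 °C
Reagents that add atoms: none
Why: SN2 dealkylation of the methyl ester by iodide (nucleophilic ester cleavage) leaves the tert-butyl ester, the isobutyrate and the ketal intact and frees the tertiary α-alkoxy acid used as radical precursor.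

**Step 6**
Reactants: 9 hex-1-en-5-yne
Product: 12 (2E)-3-methylhepta-2,6-dienoic acid, via alkenyl(dimethyl)alane 10 (not isolated), via lithium alkenylaluminate 11 (not isolated)
Conditions: Me3Al, Cp2ZrCl2 (cat.), CH2Cl2, 0 → 25 °C; n-BuLi, THF/hexane, −78 °C; CO2; aq. HCl
Reagents that add atoms: trimethylaluminium, C[Al](C)C; carbon dioxide, O=C=O
Why: Zirconium-catalysed Negishi carboalumination adds Me and Al syn across the terminal alkyne (the isolated alkene is inert) and fixes the E trisubstituted olefin (C4=C5); the derived aluminate is carboxylated with retention.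

**Step 7**
Reactants: 12 (2E)-3-methylhepta-2,6-dienoic acid
Product: 13 (2E)-3-methylhepta-2,6-dienoyl chloride
Conditions: (COCl)2, DMF (cat.), CH2Cl2, 0 → 25 °C; used crude
Reagents that add atoms: oxalyl chloride, ClC(=O)C(Cl)=O
Why: Vilsmeier-type acid chloride formation; olefin geometry is kept.

**Step 8**
Reactants: 8 (4R,5S)-4-(2-tert-butoxy-2-oxoethyl)-2,2-dimethyl-5-[(1S)-2-methyl-1-(2-methylpropanoyloxy)prop-2-en-1-yl]-1,3-dioxolane-4-carboxylic acid; 13 (2E)-3-methylhepta-2,6-dienoyl chloride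
Product: 15 tert-butyl 2-[(4R,5S)-2,2-dimethyl-4-[(2E)-3-methylhepta-2,6-dienoyl]-5-[(1S)-2-methyl-1-(2-methylpropanoyloxy)prop-2-en-1-yl]-1,3-dioxolan-4-yl]acetate, via mixed anhydride 14 (not isolated)
Conditions: Cs2CO3, Ir[dF(CF3)ppy]2(dtbbpy)PF6 (1 mol %), NiCl2·glyme (10 mol %), 4,4'-di-tert-butyl-2,2'-bipyridine (15 mol %), 1,4-dioxane, 450 nm LEDs, 25 °C
Reagents that add atoms: none
Why: Proposed new method: a diastereoselective nickel/iridium metallaphotoredox decarboxylative acylation that builds a fully substituted α-alkoxy ketone stereocentre. Acid 8 and chloride 13 form mixed anhydride 14; zerovalent nickel inserts into its less hindered dienoyl C–O bond; the photoexcited iridium complex oxidises the released tertiary α-alkoxy carboxylate; loss of CO2 gives the planar C7 dioxolanyl radical. The acyl–nickel species captures this radical on the face anti to the bulky C8 side chain, and reductive elimination gives 15 with the acyl group trans to C9 (target C7 geometry) whatever the C7 configuration of 8. The closest known reaction is the CO2-extrusion/recombination ketone synthesis from secondary α-oxy or α-amino acids and acyl chlorides; it has not been shown for tertiary α-alkoxy acids, dienoyl donors or with substrate stereocontrol.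

**Step 9**
Reactants: 15 tert-butyl 2-[(4R,5S)-2,2-dimethyl-4-[(2E)-3-methylhepta-2,6-dienoyl]-5-[(1S)-2-methyl-1-(2-methylpropanoyloxy)prop-2-en-1-yl]-1,3-dioxolan-4-yl]acetate
Product: 17 (4S,5S,6S)-2,2-dimethyl-6-[(1E)-2-methylhexa-1,5-dien-1-yl]-4-[(1S)-2-methyl-1-(2-methylpropanoyloxy)prop-2-en-1-yl]-1,3,7-trioxaspiro[4.4]nonan-8-one, via lithium alkoxide 16 (not isolated)
Conditions: LiBH(s-Bu)3, THF, −78 °C; then 25 °C; aq. NH4Cl
Reagents that add atoms: none
Why: 1,2-Reduction of the β,β-disubstituted enone by a bulky non-chelating hydride under Felkin–Anh control (C7–O7 anti to hydride, the dienyl group next to the tied-back ring carbon C8 rather than the CH2CO2t-Bu arm) should give the 6S alkoxide; this closes 5-exo-trig onto the tert-butyl ester to the γ-lactone with C5 and C8 trans.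

**Step 10**
Reactants: 17 (4S,5S,6S)-2,2-dimethyl-6-[(1E)-2-methylhexa-1,5-dien-1-yl]-4-[(1S)-2-methyl-1-(2-methylpropanoyloxy)prop-2-en-1-yl]-1,3,7-trioxaspiro[4.4]nonan-8-one
Product: 18 (1(10)Z,4E,6S,7S,8S,9S)-7,8-(isopropylidenedioxy)-9-(2-methylpropanoyloxy)germacra-1(10),4-dien-12,6-olide
Conditions: second-generation Hoveyda–Grubbs catalyst RuCl2(=CH-C6H4-2-O-i-Pr)(H2IMes) (10 mol %), 1,4-benzoquinone (10 mol %), PhMe (1 mM), 80 °C
Reagents that add atoms: none
Why: Ring-closing metathesis between the monosubstituted and the 1,1-disubstituted olefin releases ethene; a ten-membered ring that already holds the 4E olefin can take the new trisubstituted olefin only as the cis (1(10)Z) isomer.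

**Step 11**
Reactants: 18 (1(10)Z,4E,6S,7S,8S,9S)-7,8-(isopropylidenedioxy)-9-(2-methylpropanoyloxy)germacra-1(10),4-dien-12,6-olide
Product: 22 (1(10)Z,4E,6S,7S,8S,9S)-7,8-(isopropylidenedioxy)-9-(2-methylpropanoyloxy)germacra-1(10),4,11(13)-trien-12,6-olide, via lithium lactone enolate 19 (not isolated), via Mannich base 20 (not isolated), via trimethylammonium iodide 21 (not isolated)
Conditions: LiN(SiMe3)2, THF, −78 °C; [Me2N=CH2]I, −78 → 0 °C; MeI, CH2Cl2/MeOH, 25 °C; aq. NaHCO3
Reagents that add atoms: N,N-dimethylmethyleneiminium iodide (Eschenmoser's salt), C[N+](C)=C.[I-]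
Why: Eschenmoser methylenation; the lactone CH2 is the only accessible acidic site, the enolate undergoes a Mannich reaction, and quaternisation followed by E1cB loss of trimethylamine gives the exocyclic methylene without forming a stereocentre.

**Step 12**
Reactants: 22 (1(10)Z,4E,6S,7S,8S,9S)-7,8-(isopropylidenedioxy)-9-(2-methylpropanoyloxy)germacra-1(10),4,11(13)-trien-12,6-olide
Product: 23 (1(10)Z,4E,6S,7R,8S,9S)-7,8-dihydroxy-9-(2-methylpropanoyloxy)germacra-1(10),4,11(13)-trien-12,6-olide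
Conditions: AcOH/H2O (4:1), 40 °C
Reagents that add atoms: none
Why: Mild acid hydrolysis of the isopropylidene ketal frees the 7,8-diol; ester, lactone and ring olefins tolerate aqueous acetic acid, and no stereocentre is touched (the C7 descriptor returns to R only because CIP priorities change).

**Compound list**

1 | dimethyl (4R,5R)-2,2-dimethyl-1,3-dioxolane-4,5-dicarboxylate (dimethyl 2,3-O-isopropylidene-L-tartrate) | COC(=O)[C@@H]1OC(C)(C)O[C@H]1C(=O)OC | starting material
2 | lithium ester enolate of 1 (ring C5 still R) | COC(O[Li])=C1OC(C)(C)O[C@H]1C(=O)OC | intermediate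
3 | dimethyl (4R,5R)-4-(2-tert-butoxy-2-oxoethyl)-2,2-dimethyl-1,3-dioxolane-4,5-dicarboxylate (CH2CO2t-Bu cis to the C5 ester) | COC(=O)[C@]1(CC(=O)OC(C)(C)C)OC(C)(C)O[C@H]1C(=O)OC | intermediate
4 | methyl (4R,5R)-4-(2-tert-butoxy-2-oxoethyl)-5-[methoxy(methyl)carbamoyl]-2,2-dimethyl-1,3-dioxolane-4-carboxylate | COC(=O)[C@]1(CC(=O)OC(C)(C)C)OC(C)(C)O[C@H]1C(=O)N(C)OC | intermediate
5 | methyl (4R,5R)-4-(2-tert-butoxy-2-oxoethyl)-2,2-dimethyl-5-(2-methylprop-2-enoyl)-1,3-dioxolane-4-carboxylate | COC(=O)[C@]1(CC(=O)OC(C)(C)C)OC(C)(C)O[C@H]1C(=O)C(C)=C | intermediate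
6 | methyl (4R,5S)-4-(2-tert-butoxy-2-oxoethyl)-5-[(1S)-1-hydroxy-2-methylprop-2-en-1-yl]-2,2-dimethyl-1,3-dioxolane-4-carboxylate | COC(=O)[C@]1(CC(=O)OC(C)(C)C)OC(C)(C)O[C@H]1[C@@H](O)C(C)=C | intermediate
7 | methyl (4R,5S)-4-(2-tert-butoxy-2-oxoethyl)-2,2-dimethyl-5-[(1S)-2-methyl-1-(2-methylpropanoyloxy)prop-2-en-1-yl]-1,3-dioxolane-4-carboxylate | COC(=O)[C@]1(CC(=O)OC(C)(C)C)OC(C)(C)O[C@H]1[C@@H](OC(=O)C(C)C)C(C)=C | intermediate
8 | (4R,5S)-4-(2-tert-butoxy-2-oxoethyl)-2,2-dimethyl-5-[(1S)-2-methyl-1-(2-methylpropanoyloxy)prop-2-en-1-yl]-1,3-dioxolane-4-carboxylic acid | OC(=O)[C@]1(CC(=O)OC(C)(C)C)OC(C)(C)O[C@H]1[C@@H](OC(=O)C(C)C)C(C)=C | intermediate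
9 | hex-1-en-5-yne | C=CCCC#C | starting material
10 | dimethyl[(1E)-2-methylhexa-1,5-dien-1-yl]alane | C=CCC/C(C)=C/[Al](C)C | intermediate
11 | lithium butyl(dimethyl)[(1E)-2-methylhexa-1,5-dien-1-yl]aluminate | [Li+].CCCC[Al-](C)(C)/C=C(\C)CCC=C | intermediate
12 | (2E)-3-methylhepta-2,6-dienoic acid | C=CCC/C(C)=C/C(=O)O | intermediate
13 | (2E)-3-methylhepta-2,6-dienoyl chloride | C=CCC/C(C)=C/C(Cl)=O | intermediate
14 | mixed anhydride of 8 and 12 | C=CCC/C(C)=C/C(=O)OC(=O)[C@]1(CC(=O)OC(C)(C)C)OC(C)(C)O[C@H]1[C@@H](OC(=O)C(C)C)C(C)=C | intermediate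
15 | tert-butyl 2-[(4R,5S)-2,2-dimethyl-4-[(2E)-3-methylhepta-2,6-dienoyl]-5-[(1S)-2-methyl-1-(2-methylpropanoyloxy)prop-2-en-1-yl]-1,3-dioxolan-4-yl]acetate | C=CCC/C(C)=C/C(=O)[C@]1(CC(=O)OC(C)(C)C)OC(C)(C)O[C@H]1[C@@H](OC(=O)C(C)C)C(C)=C | intermediate
16 | lithium alkoxide of tert-butyl 2-[(4S,5S)-4-[(1S,2E)-1-hydroxy-3-methylhepta-2,6-dien-1-yl]-2,2-dimethyl-5-[(1S)-2-methyl-1-(2-methylpropanoyloxy)prop-2-en-1-yl]-1,3-dioxolan-4-yl]acetate | C=CCC/C(C)=C/[C@H](O[Li])[C@]1(CC(=O)OC(C)(C)C)OC(C)(C)O[C@H]1[C@@H](OC(=O)C(C)C)C(C)=C | intermediate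
17 | (4S,5S,6S)-2,2-dimethyl-6-[(1E)-2-methylhexa-1,5-dien-1-yl]-4-[(1S)-2-methyl-1-(2-methylpropanoyloxy)prop-2-en-1-yl]-1,3,7-trioxaspiro[4.4]nonan-8-one | O=C1O[C@@H](/C=C(\C)CCC=C)[C@]2(C1)OC(C)(C)O[C@H]2[C@@H](OC(=O)C(C)C)C(C)=C | intermediate
18 | (1(10)Z,4E,6S,7S,8S,9S)-7,8-(isopropylidenedioxy)-9-(2-methylpropanoyloxy)germacra-1(10),4-dien-12,6-olide (C7 has the target's spatial arrangement; its descriptor reads S because of the ketal) | C1C(=O)O[C@H]2/C=C(\C)CC/C=C(/C)[C@H](OC(=O)C(C)C)[C@@H]3OC(C)(C)O[C@@]123 | intermediate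
19 | lithium lactone enolate of 18 | C1=C(O[Li])O[C@H]2/C=C(\C)CC/C=C(/C)[C@H](OC(=O)C(C)C)[C@@H]3OC(C)(C)O[C@@]123 | intermediate
20 | 11-[(dimethylamino)methyl] derivative of 18 (C11 epimers) | CN(C)CC1C(=O)O[C@H]2/C=C(\C)CC/C=C(/C)[C@H](OC(=O)C(C)C)[C@@H]3OC(C)(C)O[C@@]123 | intermediate
21 | N-methyl trimethylammonium iodide of 20 | C[N+](C)(C)CC1C(=O)O[C@H]2/C=C(\C)CC/C=C(/C)[C@H](OC(=O)C(C)C)[C@@H]3OC(C)(C)O[C@@]123.[I-] | intermediate
22 | (1(10)Z,4E,6S,7S,8S,9S)-7,8-(isopropylidenedioxy)-9-(2-methylpropanoyloxy)germacra-1(10),4,11(13)-trien-12,6-olide | C=C1C(=O)O[C@H]2/C=C(\C)CC/C=C(/C)[C@H](OC(=O)C(C)C)[C@@H]3OC(C)(C)O[C@@]123 | intermediate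
23 | (1(10)Z,4E,6S,7R,8S,9S)-7,8-dihydroxy-9-(2-methylpropanoyloxy)germacra-1(10),4,11(13)-trien-12,6-olide, CNP0301808.4 | C=C1C(=O)O[C@H]2/C=C(\C)CC/C=C(/C)[C@H](OC(=O)C(C)C)[C@H](O)[C@]12O | target

**Step count and risks**

Total step count: 12. Longest linear sequence: 10 (steps 1–5 and 8–12; steps 6–7 make the acyl chloride).

Three steps most likely to fail:

Step 8 (the new photochemical coupling). Risks are slow capture of the tertiary radical by nickel, insertion of nickel at the wrong acyl group of the anhydride, or activation of the allylic ester. The fallback uses known chemistry and keeps the carboxyl carbon of 8 as C6, so it relies on the C7 configuration set in step 1 (only the major C7 epimer of 8 is used). It sets out from 8: 1-chloro-N,N,2-trimethylprop-1-en-1-amine in CH2Cl2 gives, under neutral conditions, the acid chloride F1. Acylation of the alkenylalane 10 (made as in step 6) with F1 under Pd(PPh3)4 (zerovalent palladium) gives dienone 15, where the fallback rejoins the route.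

Step 9 (C6 configuration). The facial preference rests on a Felkin–Anh argument without close precedent; the 6R alkoxide would give the cis-lactone. The fallback reverses the order of bond formation at C6 and sets out from 8. The acid chloride F1 (made as above) is reduced with LiAlH(O-t-Bu)3 in THF at −78 °C to the aldehyde F2. Addition of the lithium alkenylaluminate 11 (from step 6) to F2 under the same facial bias places the carbon nucleophile where hydride went before, giving the 6S alkoxide. This closes onto the tert-butyl ester to lactone 17, where the fallback rejoins the route.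

Step 10 (ring-closing metathesis). A ten-membered ring must close onto a 1,1-disubstituted olefin flanked by an acyloxy group; slow initiation, dimerisation or six-ring closure onto the C4=C5 olefin are possible. The fallback runs the metathesis on a free allylic alcohol, whose hydroxyl accelerates carbene transfer to the adjacent olefin, and acylates afterwards. It sets out from 6:
- Et3SiCl and imidazole give the triethylsilyl ether F3.
- LiI in EtOAc gives the acid F4.
- The step 8 coupling with 13 gives the dienone F5.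
- LiBH(s-Bu)3 as in step 9 gives the spiro lactone F6.
- HF·pyridine frees the allylic alcohol F7.
- Metathesis with the same ruthenium catalyst gives the macrocyclic alcohol F8.
- Acylation with isobutyric anhydride and DMAP returns to 18.

**Further compounds**

F1 | step 8 | tert-butyl 2-[(4R,5S)-4-(chlorocarbonyl)-2,2-dimethyl-5-[(1S)-2-methyl-1-(2-methylpropanoyloxy)prop-2-en-1-yl]-1,3-dioxolan-4-yl]acetate | ClC(=O)[C@]1(CC(=O)OC(C)(C)C)OC(C)(C)O[C@H]1[C@@H](OC(=O)C(C)C)C(C)=C
F2 | step 9 | tert-butyl 2-[(4R,5S)-4-formyl-2,2-dimethyl-5-[(1S)-2-methyl-1-(2-methylpropanoyloxy)prop-2-en-1-yl]-1,3-dioxolan-4-yl]acetate | O=C[C@]1(CC(=O)OC(C)(C)C)OC(C)(C)O[C@H]1[C@@H](OC(=O)C(C)C)C(C)=C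
F3 | step 10 | methyl (4R,5S)-4-(2-tert-butoxy-2-oxoethyl)-2,2-dimethyl-5-[(1S)-2-methyl-1-(triethylsilyloxy)prop-2-en-1-yl]-1,3-dioxolane-4-carboxylate | COC(=O)[C@]1(CC(=O)OC(C)(C)C)OC(C)(C)O[C@H]1[C@@H](O[Si](CC)(CC)CC)C(C)=C
F4 | step 10 | (4R,5S)-4-(2-tert-butoxy-2-oxoethyl)-2,2-dimethyl-5-[(1S)-2-methyl-1-(triethylsilyloxy)prop-2-en-1-yl]-1,3-dioxolane-4-carboxylic acid | OC(=O)[C@]1(CC(=O)OC(C)(C)C)OC(C)(C)O[C@H]1[C@@H](O[Si](CC)(CC)CC)C(C)=C
F5 | step 10 | tert-butyl 2-[(4R,5S)-2,2-dimethyl-4-[(2E)-3-methylhepta-2,6-dienoyl]-5-[(1S)-2-methyl-1-(triethylsilyloxy)prop-2-en-1-yl]-1,3-dioxolan-4-yl]acetate | C=CCC/C(C)=C/C(=O)[C@]1(CC(=O)OC(C)(C)C)OC(C)(C)O[C@H]1[C@@H](O[Si](CC)(CC)CC)C(C)=C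
F6 | step 10 | (4S,5S,6S)-2,2-dimethyl-6-[(1E)-2-methylhexa-1,5-dien-1-yl]-4-[(1S)-2-methyl-1-(triethylsilyloxy)prop-2-en-1-yl]-1,3,7-trioxaspiro[4.4]nonan-8-one | O=C1O[C@@H](/C=C(\C)CCC=C)[C@]2(C1)OC(C)(C)O[C@H]2[C@@H](O[Si](CC)(CC)CC)C(C)=C
F7 | step 10 | (4S,5S,6S)-4-[(1S)-1-hydroxy-2-methylprop-2-en-1-yl]-2,2-dimethyl-6-[(1E)-2-methylhexa-1,5-dien-1-yl]-1,3,7-trioxaspiro[4.4]nonan-8-one | O=C1O[C@@H](/C=C(\C)CCC=C)[C@]2(C1)OC(C)(C)O[C@H]2[C@@H](O)C(C)=C
F8 | step 10 | (1(10)Z,4E,6S,7S,8S,9S)-9-hydroxy-7,8-(isopropylidenedioxy)germacra-1(10),4-dien-12,6-olide | C1C(=O)O[C@H]2/C=C(\C)CC/C=C(/C)[C@H](O)[C@@H]3OC(C)(C)O[C@@]123
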